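**Assumption:** the target SMILES, read as 16-methylheptadecyl 2,3-dihydroxybenzoate (C25H42O4), has no stereocentre and no stereogenic double bond, so "single enantiomer" needs no asymmetric step.

## Retrosynthetic overview

1. 9 ⇒ 8: one global hydrogenation saturates an enol-ester C=C and removes both O-benzyl groups.
2. 8 ⇒ acid 7 + terminal alkyne 4: the alkyl C–O bond of the ester is made by Ru-vinylidene anti-Markovnikov addition of ArCO2–H across the alkyne. The fatty alcohol is never made and no acyl activation is used.
3. 4 ⇒ internal alkyne 3 (alkyne zipper) ⇒ dodec-1-yne 1 + 1-bromo-4-methylpentane 2 (acetylide alkylation).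
4. 7 ⇒ 2,3-dihydroxybenzoic acid 5 (perbenzylation, then saponification). Benzyl protection is needed because a free 2-OH could add back across the enol ester to give a benzodioxinone.
5. Rings and stereochemistry: no ring is formed (the benzene ring is bought intact). The only stereo-element en route, the Z-alkene of 8, is erased in the last step.

## Route

**Step 1**
Reactants: 1 (dodec-1-yne); 2 (1-bromo-4-methylpentane)
Product: 3 (2-methylheptadec-6-yne)
Conditions: n-BuLi (1.05 equiv), THF, −78 → 0 °C; then 2 (1.1 equiv), DMPU, NaI (cat.), 0 °C → rt, 16 h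
Reagents that add atoms: none (all heavy atoms come from 1 and 2)
Why: SN2 alkylation of a lithium acetylide with an unhindered primary bromide (branching is γ to the leaving group), accelerated by DMPU; no stereocentre is formed.

**Step 2**
Reactants: 3 (2-methylheptadec-6-yne)
Product: 4 (16-methylheptadec-1-yne)
Conditions: KH (4 equiv), H2N(CH2)3NH2 (KAPA), rt; add 3, 0 °C → rt, 3 h; then H2O
Reagents that add atoms: none
Why: Alkyne zipper (KAPA isomerisation): the triple bond walks by propargyl/allenyl anion equilibria and is trapped irreversibly as the terminal acetylide at the unbranched end, because the isopropyl terminus cannot host a terminal alkyne.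

**Step 3**
Reactants: 5 (2,3-dihydroxybenzoic acid)
Product: 6 (benzyl 2,3-bis(benzyloxy)benzoate)
Conditions: BnBr (3.5 equiv), K2CO3 (4.5 equiv), TBAI (cat.), DMF, 70 °C, 16 h
Reagents that add atoms: benzyl bromide, BrCc1ccccc1 (three benzyl groups)
Why: Williamson etherification plus carboxylate alkylation; excess reagent and heat drive alkylation of the hydrogen-bonded 2-OH.

**Step 4**
Reactants: 6 (benzyl 2,3-bis(benzyloxy)benzoate)
Product: 7 (2,3-bis(benzyloxy)benzoic acid)
Conditions: 2 M aq NaOH (4 equiv), MeOH/THF, 60 °C, 4 h; then 1 M HCl to pH 2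
Reagents that add atoms: sodium hydroxide/water, [Na+].[OH-] (one carboxyl oxygen)
Why: Saponification (BAc2) removes only the benzyl ester; aryl benzyl ethers are inert to hydroxide.

**Step 5 (key step)**
Reactants: 7 (2,3-bis(benzyloxy)benzoic acid, 1.0 equiv); 4 (16-methylheptadec-1-yne, 1.3 equiv)
Product: 8 ((Z)-16-methylheptadec-1-en-1-yl 2,3-bis(benzyloxy)benzoate)
Conditions: [RuCl2(p-cymene)]2 (2 mol%), P(4-ClC6H4)3 (6 mol%), DMAP (8 mol%), toluene, 60 °C, 16 h, Ar
Reagents that add atoms: none
Why: Ru-catalysed anti-Markovnikov hydro-oxycarbonylation of a terminal alkyne (Dixneuf/Goossen-type enol-ester synthesis): the carboxylate attacks Cα of a Ru-vinylidene to give the linear, mainly Z, enol ester, and the alkene geometry is irrelevant because it is hydrogenated next.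

**Step 6**
Reactants: 8 ((Z)-16-methylheptadec-1-en-1-yl 2,3-bis(benzyloxy)benzoate)
Product: 9 (Gentiside D, 16-methylheptadecyl 2,3-dihydroxybenzoate)
Conditions: H2 (1 atm), 10% Pd/C, EtOAc/EtOH (4:1), rt, 6 h; filter through Celite under Ar
Reagents that add atoms: none (H2 only)
Why: Heterogeneous catalytic hydrogenation saturates the enol-ester C=C to the primary alkyl ester and hydrogenolyses both aryl benzyl ethers (toluene by-product) in one operation; the alkyl benzoate and the arene are untouched and no stereocentre is created.

## Compound list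

1 | dodec-1-yne | C#CCCCCCCCCCC | starting material
2 | 1-bromo-4-methylpentane | CC(C)CCCBr | starting material
3 | 2-methylheptadec-6-yne | CC(C)CCCC#CCCCCCCCCCC | intermediate
4 | 16-methylheptadec-1-yne | CC(C)CCCCCCCCCCCCCC#C | intermediate
5 | 2,3-dihydroxybenzoic acid | OC(=O)c1cccc(O)c1O | starting material
6 | benzyl 2,3-bis(benzyloxy)benzoate | O=C(OCc1ccccc1)c1cccc(OCc2ccccc2)c1OCc1ccccc1 | intermediate
7 | 2,3-bis(benzyloxy)benzoic acid | OC(=O)c1cccc(OCc2ccccc2)c1OCc1ccccc1 | intermediate
8 | (Z)-16-methylheptadec-1-en-1-yl 2,3-bis(benzyloxy)benzoate | CC(C)CCCCCCCCCCCCC/C=C\OC(=O)c1cccc(OCc2ccccc2)c1OCc1ccccc1 | intermediate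
9 | Gentiside D (16-methylheptadecyl 2,3-dihydroxybenzoate) | CC(C)CCCCCCCCCCCCCCCOC(=O)c1cccc(O)c1O | target

## Summary

Total step count: 6.
Longest linear sequence: 4 (steps 1 → 2 → 5 → 6; the acid branch 3 → 4 → 5 → 6 is also 4).

Three steps most likely to fail, with fallbacks:

- **Step 5** (Ru addition: Markovnikov isomer, alkyne dimerisation, or a sluggish ortho-alkoxy acid). Fallback: drop the alkyne addition and form the aryl–carbonyl bond instead. Make 16-methylheptadecan-1-ol by Li2CuCl4-catalysed coupling of (4-methylpentyl)MgBr with 12-bromododecan-1-ol, then run a Pd/Xantphos alkoxycarbonylation (CO, 1 atm) of 1,2-bis(benzyloxy)-3-bromobenzene with that alcohol, and finish with the same hydrogenolysis.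
- **Step 6** (competing hydrogenolysis of the vinylic C–O bond, or incomplete debenzylation). Fallback: separate the two events with a different protecting-group logic. Carry the catechol as an acid-labile 2,2-diphenyl-1,3-benzodioxole or bis-MOM ether, reduce the enol-ester C=C with a homogeneous Rh catalyst (no C–O hydrogenolysis), then unmask with acid.
- **Step 2** (zipper: incomplete migration or allene/internal-alkyne contaminants on a waxy C18 hydrocarbon). Fallback: build the terminal alkyne without isomerisation. Do a Li2CuCl4-catalysed mono-coupling of (4-methylpentyl)MgBr with excess 1,10-dibromodecane to give 1-bromo-14-methylpentadecane, then SN2 displacement with lithium acetylide·ethylenediamine in DMSO to give 4.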